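## Structural features

Target 15 is a dearomatised, bicyclic acylphloroglucinol. Ring A (C3a, C4 to C7, C7a) is a cyclohexene with a ketone at C4, a gem-dimethyl group at C5, a carbonyl at C6 and the (R)-2-methylbutanoyl group at C7; ring B (O1, C2, C3, C3a, C7a) is a dihydrofuran fused along C3a–C7a. O1–C7a=C7, flanked by the C6 and acyl carbonyls, is a doubly activated vinylogous ester, that is, an O-alkylated enol of a β-triketone. There are four stereocentres: the all-carbon quaternary C3a (S, prenyl), C2 (R) with its substituent cis to the prenyl group across ring B, the tertiary carbinol (S) bonded directly to C2, and the remote acyl α-carbon (R). Fragile parts are the two trisubstituted alkenes and the tertiary alcohol (acid, electrophilic oxidants), the enolisable acyl α-centre, C7a (addition–elimination), and, whenever C2 bears a vinyl or acyl group, the C2–O1 bond and the C2 hydrogen. The real difficulty is C3a: it has no heteroatom or hydrogen to steer its formation and must be set in a defined relation to C2 and, through C2, to the carbinol carbon. The key step exploits the trione hidden in the two rings: C3a lies between the C4 and C7a carbonyls and is nucleophilic, and because C5 is fully substituted, C4 cannot enolise once C3a is quaternary, so only the C7a oxygen (enolisable towards C7) can reach C2. A four-carbon bis-electrophile can therefore be joined through C3 to C3a and through C2 to O1 in one operation, leaving a vinyl group on C2 as the handle for the side chain.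

## Logic of the disconnections

15 is cut between the carbinol carbon and the first methylene of its six-carbon chain, leading to 12 and, through 14, to 13. This is the one C–C bond whose formation from a ketone also creates the hydroxyl-bearing stereocentre next to C2. The cut removes one stereocentre and six carbons. The forward step must pick the side-chain carbonyl among four and one of its faces under 1,2-induction from C2.

12 is traced to 11 by exchanging the ketone oxygen for a terminal alkene; no skeletal bond is cut. A vinyl group is what a π-allyl ring closure leaves on C2, and unlike the acetyl group it does not make C2 epimerisable. The forward step must oxidise a monosubstituted alkene at its internal carbon beside a trisubstituted alkene and leave C2 untouched.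

11 is cut at C3a–C3 and at O1–C2, giving 7 and 9, with 10 between them. Both bonds are allylic in the forward sense, so one catalyst can make them in sequence. Ring B and both ring stereocentres disappear, and 7 has no stereocentre in its ring. The forward step demands catalyst control of two faces and carbon-before-oxygen reactivity. 7 is kept as the free enol and 9 as the bis(methyl carbonate), so that base is released only as fast as ionisation occurs.

9 is cut at its two carbonate C–O bonds to 8, which fixes the Z geometry from a commercial diol. The forward step is a simple double acylation.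

7 is cut at the bond between C3a and the prenyl CH2, giving 5 and 6. C3a is the only ring carbon of 5 that still carries hydrogen, so the position is not in question. The forward step must stop after one alkylation.

5 is cut at the two methyl–ring bonds of the future C5, giving 4. Both methyl groups go onto the same carbon, and the dearomatisation turns the phenol into the trione needed later. The forward step must tolerate the acyl α-centre under base.

4 is cut at the aryl–acyl bond to 3 and 2, and 2 is traced to 1. The symmetry of 3 makes the regiochemistry trivial, and the acyl stereocentre comes from the chiral pool. The forward steps must keep this centre intact under acidic activation.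

## Other disconnections considered

Alternative 1: The cut is C3a–C4 in ring A. In the forward direction, ester A2 already holds ring B, C2, the silylated carbinol and the prenyl group on the future C3a. It is deprotonated at C3a, γ to the C6 carbonyl, and the γ-carbon of the dienolate acylates onto the tethered pentafluorophenyl ester to give A1.
- In its favour: C2 and the carbinol are made beforehand by reagent-controlled chemistry. This is better than the chosen plan, where the carbinol rests on 1,2-induction.
- In its favour: ring size enforces γ-attack, and the ester should approach anti to the C2 side chain, which is the target's cis relation. This is at least the equal of a ligand-controlled closure.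
- Against: A1 lacks the C7 acyl group. C-acylation of a vinylogous ester at C7 with an enolisable, α-chiral acyl donor is an extra and uncertain operation (O-acylation, loss of the acyl stereocentre), followed by desilylation.
- Against: A2 needs a long linear build-up.
- Comparison: the mechanism is simpler (polar, no metal), but only one ring bond and one stereocentre are made where the chosen step makes two of each, and step economy is clearly poorer.

Alternative 2: The cut is O1–C7a. In the forward direction, a chiral phosphoric acid lets the C2 hydroxyl of trione A4 condense with one of the two diastereotopic carbonyls flanking C3a, giving A3.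
- In its favour: C2 and the carbinol are again pre-set (better than the chosen plan), and the ring closure itself is simple and metal-free.
- Against: A3 has neither the gem-dimethyl group nor the acyl group. C5 dimethylation must then compete with C7, and the C7 acylation problem of Alternative 1 returns.
- Against: hemiketal formation and dehydration are reversible under acid, so the two closures can equilibrate and the kinetic preference of the catalyst may be lost. The chain stereocentres may match or oppose the catalyst.
- Against: making A4 still requires an uncontrolled gem-dialkylation at the future C3a.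
- Comparison: equal or better for C2 and the carbinol, comparable uncertainty for C3a, reversible against irreversible bond formation, and at least three more steps after the key step.

Alternative 3: The cuts are C3a–C3 and O1–C7a. In the forward direction, the dianion of 7 opens epoxide A6 at its CH2 carbon. On acid work-up the freed C2 hydroxyl condenses with the C7a carbonyl to give A5, and desilylation would give 15.
- In its favour: it is the shortest plan, two steps from 7 against three, so it is better in step economy.
- In its favour: C2 and the carbinol come from asymmetric epoxidation, which is better than the chosen plan.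
- In its favour: the cyclodehydration is self-correcting, because a hemiketal at C4 cannot dehydrate. This equals the site-selectivity argument of the chosen plan.
- Against: nothing controls C3a. The planar dianion meets a remote stereocentre, so both C3a epimers are to be expected and must be separated.
- Against: epoxides are sluggish electrophiles for strongly stabilised enolates, more so next to a quaternary silyloxy carbon, and Lewis acid activation endangers the epoxide and the silyl ether.
- Comparison: superior in convergence and in the chain stereocentres, inferior at the quaternary centre, which is the crux of the structure. The chosen plan addresses C3a by catalyst control and pays with a less certain carbinol.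

Key step: step 6

Remark on the chemistry: the sense of induction of the diphosphine cannot be assigned with certainty for this nucleophile, so the route is written for the antipode that gives the 3aS series. 10 is drawn as the E alkene, and its geometry is erased on ionisation.

## Route

Step 1
Reactants: 1 (R)-2-methylbutanoic acid
Product: 2 (R)-2-methylbutanoyl chloride
Conditions: SOCl2 (1.5 equiv), neat, 40 °C; distillation
Reagents that add atoms: thionyl chloride, ClS(Cl)=O
Why: Standard conversion of an acid into its chloride through the chlorosulfite; no base is present, so ketene formation and loss of the α-stereocentre are not expected.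

Step 2
Reactants: 3 phloroglucinol (anhydrous); 2 (R)-2-methylbutanoyl chloride
Product: 4 (2R)-2-methyl-1-(2,4,6-trihydroxyphenyl)butan-1-one
Conditions: AlCl3 (4 equiv), PhNO2/CH2Cl2, 0 °C to rt; ice, 1 M HCl
Reagents that add atoms: none
Why: Friedel–Crafts C-acylation; all three ring CH positions of 3 are equivalent and the first acyl group deactivates the ring against a second. The aluminium chelate between the ketone and an ortho oxygen should hold the α-centre against enolisation.

Step 3
Reactants: 4 (2R)-2-methyl-1-(2,4,6-trihydroxyphenyl)butan-1-one
Product: 5 3,5-dihydroxy-6,6-dimethyl-2-[(2R)-2-methylbutanoyl]cyclohexa-2,4-dien-1-one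
Conditions: MeI (2.5 equiv), NaOMe (3.5 equiv), MeOH, 0 °C to rt; 1 M HCl
Reagents that add atoms: iodomethane, CI
Why: Dearomatising double C-methylation of the acylphloroglucinol anion, the known entry to acylfilicinic acids; the once-methylated carbon is the most electron-rich site and takes the second methyl group, after which the β-triketone anion is too stabilised to react quickly again. The acyl α-hydrogen should not be removed from a species that is already anionic.

Step 4
Reactants: 5 3,5-dihydroxy-6,6-dimethyl-2-[(2R)-2-methylbutanoyl]cyclohexa-2,4-dien-1-one; 6 prenyl bromide (1-bromo-3-methylbut-2-ene)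
Product: 7 3,5-dihydroxy-6,6-dimethyl-2-[(2R)-2-methylbutanoyl]-4-(3-methylbut-2-en-1-yl)cyclohexa-2,4-dien-1-one
Conditions: NaOMe (2.0 equiv), MeOH, 0 °C, slow addition of 6 (0.95 equiv), argon; 1 M HCl
Reagents that add atoms: none
Why: SN2 C-alkylation of the vinylogous enolate at the only ring carbon that still carries hydrogen; the protic solvent solvates the oxygens and favours carbon attack, and a slight deficit of 6 limits a second prenylation. 7 is kept under argon because electron-rich enolised triones of this kind autoxidise.

Step 5
Reactants: 8 (Z)-but-2-ene-1,4-diol
Product: 9 (2Z)-but-2-ene-1,4-diyl dimethyl biscarbonate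
Conditions: ClCO2Me (2.5 equiv), pyridine (3 equiv), CH2Cl2, 0 °C to rt
Reagents that add atoms: methyl chloroformate, COC(=O)Cl
Why: Routine O-acylation of both primary allylic alcohols; the alkene geometry is not touched.

Step 6
Reactants: 7 3,5-dihydroxy-6,6-dimethyl-2-[(2R)-2-methylbutanoyl]-4-(3-methylbut-2-en-1-yl)cyclohexa-2,4-dien-1-one; 9 (2Z)-but-2-ene-1,4-diyl dimethyl biscarbonate
Product: 11 (2R,3aS)-2-ethenyl-5,5-dimethyl-7-[(2R)-2-methylbutanoyl]-3a-(3-methylbut-2-en-1-yl)-3,3a-dihydro-1-benzofuran-4,6(2H,5H)-dione, via C3a-allylated monocarbonate 10 (not isolated)
Conditions: Pd2(dba)3·CHCl3 (2.5 mol%), L (7.5 mol%, enantiomer giving 11; L = N,N'-(trans-cyclohexane-1,2-diyl)bis[2-(diphenylphosphino)benzamide]), CH2Cl2, 0 °C to rt, argon, no added base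
Reagents that add atoms: none
Why: Zerovalent palladium ionises one carbonate of 9, loss of CO2 leaves methoxide, and this deprotonates the acidic enol 7, so a cationic π-allyl complex and the trione anion meet without added base. C3a attacks the CH2 terminus remote from the CH2OCO2Me group from outside the metal to give 10; O-allylated material is an allylic vinylogous ester, should re-ionise and be funnelled to the C–C product. In 10 the second carbonate ionises and the C7a enolate oxygen attacks the internal allyl carbon, which closes ring B in the 5-exo mode and leaves the vinyl group on C2; attack at the allyl terminus would need a seven-membered ring and attack by C7 a bridged one. The closest known reaction type is the palladium-catalysed [3+2] annulation of 1,3-dicarbonyl compounds with but-2-ene-1,4-diyl dicarbonates to 2-vinyl-2,3-dihydrofurans, joined here to the dearomatising allylation of acylphloroglucinols. C3a is controlled by the ligand, whose chiral pocket decides which face of the planar anion meets the allyl terminus. C2 is controlled by the ligand together with the now fixed C3a: the diastereomeric π-allyl complexes interconvert through the η1 form at the unsubstituted terminus faster than they close, so the faster-closing one decides (Curtin–Hammett). The step needs site selectivity for C3a over C7 and oxygen, secured by the acyl group, which makes C7 hindered and its alkylation reversible, and for the C7a oxygen over the C4 oxygen, secured by the C5 gem-dimethyl group, which forbids enolisation of C4 while C7 of 10 keeps an acidic hydrogen. The reaction is stopped at full conversion because the allylic C2–O1 bond of 11 can ionise again.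

Step 7
Reactants: 11 (2R,3aS)-2-ethenyl-5,5-dimethyl-7-[(2R)-2-methylbutanoyl]-3a-(3-methylbut-2-en-1-yl)-3,3a-dihydro-1-benzofuran-4,6(2H,5H)-dione
Product: 12 (2R,3aS)-2-acetyl-5,5-dimethyl-7-[(2R)-2-methylbutanoyl]-3a-(3-methylbut-2-en-1-yl)-3,3a-dihydro-1-benzofuran-4,6(2H,5H)-dione
Conditions: PdCl2(quinox) (5 mol%; quinox = 2-(4,5-dihydrooxazol-2-yl)quinoline), AgSbF6 (12 mol%), 70% aq. t-BuOOH (12 equiv), CH2Cl2, 0 °C to rt
Reagents that add atoms: tert-butyl hydroperoxide, CC(C)(C)OO
Why: Peroxide-mediated Wacker-type oxidation: the cationic divalent palladium complex binds only the unhindered monosubstituted alkene, the peroxide oxygen is delivered to the internal carbon and a 1,2-hydride shift gives the methyl ketone. This variant is chosen because it is known to give ketones, not aldehydes, from alkenes with an allylic oxygen and runs without base or a build-up of zerovalent palladium, so C2 should keep its configuration. The trisubstituted prenyl alkene is not a substrate for this oxidation.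

Step 8
Reactants: 12 (2R,3aS)-2-acetyl-5,5-dimethyl-7-[(2R)-2-methylbutanoyl]-3a-(3-methylbut-2-en-1-yl)-3,3a-dihydro-1-benzofuran-4,6(2H,5H)-dione; 13 5-bromo-2-methylpent-2-ene
Product: 15 (2R,3aS)-2-[(2S)-2-hydroxy-6-methylhept-5-en-2-yl]-5,5-dimethyl-7-[(2R)-2-methylbutanoyl]-3a-(3-methylbut-2-en-1-yl)-3,3a-dihydro-1-benzofuran-4,6(2H,5H)-dione, via 4-methylpent-3-enylmagnesium bromide 14 (not isolated)
Conditions: 13, Mg, THF, rt; then 12, THF, −78 °C; sat. aq. NH4Cl at −78 °C
Reagents that add atoms: none
Why: Grignard addition to the most electrophilic and least hindered carbonyl, the α-oxygenated methyl ketone; C4 is flanked by two quaternary carbons and the C6 and acyl carbonyls are deactivated vinylogous ester carbonyls. O1 is a vinylogous ester oxygen with a delocalised lone pair and a poor donor, so the addition should follow the polar Felkin–Anh (Cornforth) sense, with attack anti to the C2–O1 bond and past the C2 hydrogen. For (2R)-12 with the six-carbon chain as the incoming group this face gives the (S)-carbinol, whereas a chelate through O1 would give the epimer, and the cold quench keeps the magnesium alkoxide from displacing O1.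

## Compound list

1 | (R)-2-methylbutanoic acid | CC[C@@H](C)C(=O)O | starting material
2 | (R)-2-methylbutanoyl chloride | CC[C@@H](C)C(=O)Cl | intermediate
3 | phloroglucinol | Oc1cc(O)cc(O)c1 | starting material
4 | (2R)-2-methyl-1-(2,4,6-trihydroxyphenyl)butan-1-one | CC[C@@H](C)C(=O)c1c(O)cc(O)cc1O | intermediate
5 | 3,5-dihydroxy-6,6-dimethyl-2-[(2R)-2-methylbutanoyl]cyclohexa-2,4-dien-1-one | CC[C@@H](C)C(=O)C1=C(O)C=C(O)C(C)(C)C1=O | intermediate
6 | prenyl bromide (1-bromo-3-methylbut-2-ene) | CC(C)=CCBr | starting material
7 | 3,5-dihydroxy-6,6-dimethyl-2-[(2R)-2-methylbutanoyl]-4-(3-methylbut-2-en-1-yl)cyclohexa-2,4-dien-1-one | CC[C@@H](C)C(=O)C1=C(O)C(CC=C(C)C)=C(O)C(C)(C)C1=O | intermediate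
8 | (Z)-but-2-ene-1,4-diol | OC/C=C\CO | starting material
9 | (2Z)-but-2-ene-1,4-diyl dimethyl biscarbonate | COC(=O)OC/C=C\COC(=O)OC | intermediate
10 | methyl (2E)-4-[(1R)-2-hydroxy-5,5-dimethyl-3-[(2R)-2-methylbutanoyl]-1-(3-methylbut-2-en-1-yl)-4,6-dioxocyclohex-2-en-1-yl]but-2-en-1-yl carbonate (same spatial arrangement at the ring carbon as C3a of 11; the descriptor differs only through the ranking rules) | CC[C@@H](C)C(=O)C1=C(O)[C@](CC=C(C)C)(C/C=C/COC(=O)OC)C(=O)C(C)(C)C1=O | intermediate (not isolated)
11 | (2R,3aS)-2-ethenyl-5,5-dimethyl-7-[(2R)-2-methylbutanoyl]-3a-(3-methylbut-2-en-1-yl)-3,3a-dihydro-1-benzofuran-4,6(2H,5H)-dione | CC[C@@H](C)C(=O)C1=C2O[C@@H](C=C)C[C@]2(CC=C(C)C)C(=O)C(C)(C)C1=O | intermediate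
12 | (2R,3aS)-2-acetyl-5,5-dimethyl-7-[(2R)-2-methylbutanoyl]-3a-(3-methylbut-2-en-1-yl)-3,3a-dihydro-1-benzofuran-4,6(2H,5H)-dione | CC[C@@H](C)C(=O)C1=C2O[C@@H](C(C)=O)C[C@]2(CC=C(C)C)C(=O)C(C)(C)C1=O | intermediate
13 | 5-bromo-2-methylpent-2-ene | CC(C)=CCCBr | starting material
14 | 4-methylpent-3-enylmagnesium bromide | CC(C)=CCC[Mg]Br | intermediate (not isolated)
15 | (2R,3aS)-2-[(2S)-2-hydroxy-6-methylhept-5-en-2-yl]-5,5-dimethyl-7-[(2R)-2-methylbutanoyl]-3a-(3-methylbut-2-en-1-yl)-3,3a-dihydro-1-benzofuran-4,6(2H,5H)-dione | CC[C@@H](C)C(=O)C1=C2O[C@@H]([C@@](C)(O)CCC=C(C)C)C[C@]2(CC=C(C)C)C(=O)C(C)(C)C1=O | target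

## Step count and least certain steps

Total: 8 steps. Longest linear sequence: 7 steps (1, 2, 3, 4, 6, 7, 8); step 5 is a one-step side branch.

Step 6 (key step). The most likely failure is mismatched double stereodifferentiation. The ligand antipode that selects the right face at C3a may close ring B from the wrong π-allyl face, because the second event is also influenced by the new quaternary centre. The delocalised anion also attacks from outside the metal, far from the chiral pocket, which can erode the first selection. Slow closure would let β-hydride loss from the second π-allyl complex compete. The fallback sets out from 7 (with 9) and returns at 11. The annulation is run with the antipode that is best for C3a, and the product in which vinyl and prenyl are trans, (2S,3aS)-2-ethenyl-5,5-dimethyl-7-[(2R)-2-methylbutanoyl]-3a-(3-methylbut-2-en-1-yl)-3,3a-dihydro-1-benzofuran-4,6(2H,5H)-dione F1, is isolated. It is then treated with Pd2(dba)3·CHCl3 and the mirror-image ligand, or with the achiral Ph2PCH2CH2PPh2, in CH2Cl2. Because O1 belongs to a vinylogous acid, zerovalent palladium should re-ionise the allylic C2–O1 bond as it would an allylic ester. The π-allyl faces then exchange, and the ring recloses to 11 under the control of the second ligand or under thermodynamic control. C2 is thus corrected in a separate, known type of palladium-catalysed allylic equilibration.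

Step 8. The most likely failure is addition from the other face of the ketone, if O1 still chelates magnesium well enough to reverse the predicted sense. Partial enolisation of the methyl ketone by the basic reagent, with epimerisation at C2, is the second concern. The fallback sets out from 12 and returns at 15 with the two carbon groups introduced in the opposite order. Kinetic deprotonation of the methyl group (LiN(i-Pr)2, THF, −78 °C) and alkylation with 6 (DMPU, −78 to −40 °C) would give (2R,3aS)-5,5-dimethyl-7-[(2R)-2-methylbutanoyl]-3a-(3-methylbut-2-en-1-yl)-2-(5-methylhex-4-enoyl)-3,3a-dihydro-1-benzofuran-4,6(2H,5H)-dione F2. MeMgBr (THF, −78 °C) then adds to F2. Since methyl now enters from the face that the six-carbon chain used in step 8, the same facial preference gives the opposite carbinol configuration. Whichever sense the C2 acyl group shows, one of the two orders leads to 15. The price is one more step and a strongly basic alkylation on an epimerisable substrate.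

Step 7. The most likely failure is delivery of oxygen to the terminal carbon, because the electron-withdrawing allylic oxygen disfavours positive charge at the internal carbon. The second concern is ionisation of the allylic C2–O1 bond by transient zerovalent palladium, with loss of C2 configuration. No other method oxidises a monosubstituted alkene at its internal carbon beside a trisubstituted one with comparable reliability, so the fallback avoids the oxidation altogether. It sets out from 7 and returns at 12, forming the same two bonds (C3a–C3, O1–C2) at the ketone oxidation level. But-3-en-2-one is brominated to 3,4-dibromobutan-2-one F3. With Cs2CO3 and N-(9-anthracenylmethyl)cinchoninium or -cinchonidinium bromide (the pseudoenantiomer chosen for 3aS in 12) in toluene at low temperature, F3 loses HBr to give 3-bromobut-3-en-2-one F4 in the flask. C3a of the anion of 7 adds to the CH2 terminus of F4 to give the Michael adduct 2-hydroxy-5,5-dimethyl-3-[(2R)-2-methylbutanoyl]-1-(2-bromo-3-oxobutyl)-1-(3-methylbut-2-en-1-yl)cyclohex-2-ene-4,6-dione F5. The C7a enolate oxygen then displaces bromide (5-exo-tet) to give 12. This known tandem Michael addition and O-alkylation would leave C3a to the chiral ammonium salt and C2 to equilibration under base. It is therefore weaker in stereocontrol than steps 6 and 7 and is held in reserve.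

Step 4. The most likely failure is over-alkylation. The anion of 7 is about as nucleophilic as that of 5, so a second prenylation at the same carbon and some O-prenylation compete. The fallback sets out from 5 and returns at 7 and makes no new compound (F0). It changes the mechanism from enolate SN2 to electrophilic substitution of the neutral enol: 2-methylbut-3-en-2-ol, BF3·OEt2, dioxane, rt. Under acid the dearomatising second alkylation is disfavoured; the competing process to watch is ring closure of the prenyl group onto a neighbouring enol oxygen.

## Further compounds

F1 | step 6 | (2S,3aS)-2-ethenyl-5,5-dimethyl-7-[(2R)-2-methylbutanoyl]-3a-(3-methylbut-2-en-1-yl)-3,3a-dihydro-1-benzofuran-4,6(2H,5H)-dione | CC[C@@H](C)C(=O)C1=C2O[C@H](C=C)C[C@]2(CC=C(C)C)C(=O)C(C)(C)C1=O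
F2 | step 8 | (2R,3aS)-5,5-dimethyl-7-[(2R)-2-methylbutanoyl]-3a-(3-methylbut-2-en-1-yl)-2-(5-methylhex-4-enoyl)-3,3a-dihydro-1-benzofuran-4,6(2H,5H)-dione | CC[C@@H](C)C(=O)C1=C2O[C@@H](C(=O)CCC=C(C)C)C[C@]2(CC=C(C)C)C(=O)C(C)(C)C1=O
F3 | step 7 | 3,4-dibromobutan-2-one | CC(=O)C(Br)CBr
F4 | step 7 | 3-bromobut-3-en-2-one | CC(=O)C(Br)=C
F5 | step 7 | 2-hydroxy-5,5-dimethyl-3-[(2R)-2-methylbutanoyl]-1-(2-bromo-3-oxobutyl)-1-(3-methylbut-2-en-1-yl)cyclohex-2-ene-4,6-dione (ring carbon as in 10; both C–Br epimers) | CC[C@@H](C)C(=O)C1=C(O)[C@](CC=C(C)C)(CC(Br)C(C)=O)C(=O)C(C)(C)C1=O
F0 | step 4 | none | none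
A1 | alternative 1 | (2R,3aS)-5,5-dimethyl-3a-(3-methylbut-2-en-1-yl)-2-[(2S)-6-methyl-2-(triethylsilyloxy)hept-5-en-2-yl]-3,3a-dihydro-1-benzofuran-4,6(2H,5H)-dione | O=C1C=C2O[C@@H]([C@@](C)(O[Si](CC)(CC)CC)CCC=C(C)C)C[C@]2(CC=C(C)C)C(=O)C1(C)C
A2 | alternative 1 | pentafluorophenyl (4E)-2,2-dimethyl-4-[(5R)-3-(3-methylbut-2-en-1-yl)-5-[(2S)-6-methyl-2-(triethylsilyloxy)hept-5-en-2-yl]oxolan-2-ylidene]-3-oxobutanoate (either configuration at the prenyl-bearing carbon) | CC(C)(C(=O)Oc1c(F)c(F)c(F)c(F)c1F)C(=O)/C=C1/O[C@@H]([C@@](C)(O[Si](CC)(CC)CC)CCC=C(C)C)CC1CC=C(C)C
A3 | alternative 2 | (2R,3aS)-3a-(3-methylbut-2-en-1-yl)-2-[(2S)-6-methyl-2-(triethylsilyloxy)hept-5-en-2-yl]-3,3a-dihydro-1-benzofuran-4,6(2H,5H)-dione | O=C1C=C2O[C@@H]([C@@](C)(O[Si](CC)(CC)CC)CCC=C(C)C)C[C@]2(CC=C(C)C)C(=O)C1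
A4 | alternative 2 | 2-[(2R,3S)-2-hydroxy-3,7-dimethyl-3-(triethylsilyloxy)oct-6-en-1-yl]-2-(3-methylbut-2-en-1-yl)cyclohexane-1,3,5-trione | O=C1CC(=O)C(CC=C(C)C)(C[C@@H](O)[C@@](C)(O[Si](CC)(CC)CC)CCC=C(C)C)C(=O)C1
A5 | alternative 3 | (2R,3aS)-5,5-dimethyl-7-[(2R)-2-methylbutanoyl]-3a-(3-methylbut-2-en-1-yl)-2-[(2S)-6-methyl-2-(triethylsilyloxy)hept-5-en-2-yl]-3,3a-dihydro-1-benzofuran-4,6(2H,5H)-dione | CC[C@@H](C)C(=O)C1=C2O[C@@H]([C@@](C)(O[Si](CC)(CC)CC)CCC=C(C)C)C[C@]2(CC=C(C)C)C(=O)C(C)(C)C1=O
A6 | alternative 3 | triethyl{[(2S)-6-methyl-2-[(2R)-oxiran-2-yl]hept-5-en-2-yl]oxy}silane | C1O[C@H]1[C@@](C)(O[Si](CC)(CC)CC)CCC=C(C)C
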